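**Retrosynthetic overview**

- Numbering: ring A is the cyclohexadienone, with C1 (C=O), C2 (allyl), C3, C4 (quaternary, OMe and side chain), C5 (OMe), C6; C7 is the CHMe carbon of the side chain; ring B is the dimethoxyphenyl ring. The strategy rests on the 1,3-related oxygens on C1 and C5 of ring A together with the fully substituted C4 next to C5, which is the imprint of a vinylketene/ynol ether annulation that cannot aromatise.
- Target 25 is traced to siloxy dienone 23 by exchanging the roles of the two oxygens: methyl onto the C5 carbonyl oxygen, silyl off O1.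
- 23 is disconnected to acid chloride 16 and triisopropylsiloxyacetylene 19: C5–C6 and C1–C2 by [2+2], then 4π opening and 6π closure forming C4–C5.
- 16 comes from α-methoxy aldehyde 10 and allylphosphonate 13 (C2=C3); 10 comes from aldehyde 5 by vinyl addition, O-methylation and ozonolysis; 5 comes from an Evans benzylation of 1 with 2, which sets C7.
- Ring order: ring B is bought; ring A is the only ring made, in step 12.

Key step: step 12

Remark: the olefination of step 8 should give mainly the (2E) enoate, so the acid chloride is carried as the (2E) isomer and as a mixture of C4 epimers; both elements vanish when the vinylketene forms and need no control.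
Remark: species that differ from a numbered compound only by loss of a proton (enolates, alkoxides, acetylide, phosphonate anions, carboxylates) are treated as forms of that compound and carry no number of their own.

**Route**

Step 1
Reactants: 1 (S)-4-benzyl-3-propanoyl-1,3-oxazolidin-2-one; 2 3,4-dimethoxybenzyl bromide
Product: 3 (S)-4-benzyl-3-[(2R)-3-(3,4-dimethoxyphenyl)-2-methylpropanoyl]-1,3-oxazolidin-2-one
Conditions: NaN(SiMe3)2, THF, −78 °C; then 2, −78 to −40 °C
Reagents that add atoms: none
Why: Evans asymmetric alkylation, in which the chelated sodium (Z)-enolate of 1 is benzylated on the face away from the 4-benzyl group, which should set C7 as R.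

Step 2
Reactants: 3 (S)-4-benzyl-3-[(2R)-3-(3,4-dimethoxyphenyl)-2-methylpropanoyl]-1,3-oxazolidin-2-one
Product: 4 (2R)-3-(3,4-dimethoxyphenyl)-2-methylpropan-1-ol
Conditions: LiBH4, H2O (1 equiv), Et2O, 0 °C
Reagents that add atoms: none
Why: Reductive cleavage of the N-acyloxazolidinone by hydride attack at the exocyclic carbonyl releases the primary alcohol and the auxiliary without touching C7.

Step 3
Reactants: 4 (2R)-3-(3,4-dimethoxyphenyl)-2-methylpropan-1-ol
Product: 5 (2R)-3-(3,4-dimethoxyphenyl)-2-methylpropanal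
Conditions: Dess–Martin periodinane, CH2Cl2, 0 °C to rt
Reagents that add atoms: none
Why: Dess–Martin oxidation is non-basic, so the α-stereocentre C7 should survive if 5 is used at once.

Step 4
Reactants: 5 (2R)-3-(3,4-dimethoxyphenyl)-2-methylpropanal; 6 vinylmagnesium bromide
Product: 7 (4R)-5-(3,4-dimethoxyphenyl)-4-methylpent-1-en-3-ol (mixture of C3 epimers)
Conditions: CH2=CHMgBr, THF, −78 °C; then H2O
Reagents that add atoms: none
Why: Grignard 1,2-addition at low temperature should outrun enolisation of 5, and the new carbinol centre (future C4) may form as a mixture because it becomes trigonal in step 12.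

Step 5
Reactants: 7 (4R)-5-(3,4-dimethoxyphenyl)-4-methylpent-1-en-3-ol
Product: 8 4-[(2R)-3-methoxy-2-methylpent-4-en-1-yl]-1,2-dimethoxybenzene (mixture of C3 epimers)
Conditions: NaH, MeI, THF, 0 °C to rt
Reagents that add atoms: iodomethane, CI
Why: Williamson etherification of the sodium alkoxide, the only acidic site in 7.

Step 6
Reactants: 8 4-[(2R)-3-methoxy-2-methylpent-4-en-1-yl]-1,2-dimethoxybenzene
Product: 10 (3R)-4-(3,4-dimethoxyphenyl)-2-methoxy-3-methylbutanal (mixture of C2 epimers), via ozonide 9 (not isolated)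
Conditions: O3, CH2Cl2, −78 °C (Sudan Red 7B end point); then PPh3, −78 °C to rt
Reagents that add atoms: ozone, [O-][O+]=O
Why: Ozonolysis with a limited ozone dose cleaves the terminal alkene much faster than it attacks the dimethoxyarene, and PPh3 reduces the ozonide to the α-methoxy aldehyde.

Step 7
Reactants: 11 triethyl phosphonoacetate; 12 allyl bromide
Product: 13 ethyl 2-(diethoxyphosphoryl)pent-4-enoate (racemic)
Conditions: NaH, THF, 0 °C; then allyl bromide, rt
Reagents that add atoms: none
Why: SN2 C-alkylation of the stabilised phosphonoacetate anion, with a slight excess of 11 to favour monoalkylation.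

Step 8
Reactants: 10 (3R)-4-(3,4-dimethoxyphenyl)-2-methoxy-3-methylbutanal; 13 ethyl 2-(diethoxyphosphoryl)pent-4-enoate
Product: 14 ethyl (2E,5R)-6-(3,4-dimethoxyphenyl)-4-methoxy-5-methyl-2-(prop-2-en-1-yl)hex-2-enoate (mixture of C4 epimers)
Conditions: NaH, THF, 0 °C; then 10, 0 °C to rt
Reagents that add atoms: none
Why: Horner–Wadsworth–Emmons olefination forms C2=C3, the α-branched phosphonate favouring the (2E) enoate; neither this geometry nor the epimerisable C4 matters later.

Step 9
Reactants: 14 ethyl (2E,5R)-6-(3,4-dimethoxyphenyl)-4-methoxy-5-methyl-2-(prop-2-en-1-yl)hex-2-enoate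
Product: 15 (2E,5R)-6-(3,4-dimethoxyphenyl)-4-methoxy-5-methyl-2-(prop-2-en-1-yl)hex-2-enoic acid (mixture of C4 epimers)
Conditions: LiOH, THF/MeOH/H2O, rt; then dilute HCl, 0 °C
Reagents that add atoms: lithium hydroxide, [Li+].[OH-]
Why: Saponification of the ethyl ester; C7 is not α to a carbonyl group and is not at risk.

Step 10
Reactants: 15 (2E,5R)-6-(3,4-dimethoxyphenyl)-4-methoxy-5-methyl-2-(prop-2-en-1-yl)hex-2-enoic acid
Product: 16 (2E,5R)-6-(3,4-dimethoxyphenyl)-4-methoxy-5-methyl-2-(prop-2-en-1-yl)hex-2-enoyl chloride (mixture of C4 epimers; acyl carbon = future C5, then C2, C3, C4 and C7 along the chain)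
Conditions: (COCl)2, DMF (cat.), CH2Cl2, 0 °C to rt; evaporation, used crude
Reagents that add atoms: oxalyl chloride, O=C(Cl)C(=O)Cl
Why: Vilsmeier-type activation with oxalyl chloride and catalytic DMF gives the acid chloride with only gaseous by-products.

Step 11
Reactants: 17 acetylene
Product: 19 triisopropylsiloxyacetylene [ethynyloxytri(propan-2-yl)silane], via lithium ethynolate 18 (not isolated)
Conditions: HC≡CH (excess), n-BuLi, THF, −78 °C; t-BuOOLi (from t-BuOOH and LiN(SiMe3)2), −78 to −10 °C; i-Pr3SiOTf, −78 to 0 °C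
Reagents that add atoms: tert-butyl hydroperoxide, CC(C)(C)OO; triisopropylsilyl trifluoromethanesulfonate, CC(C)[Si](C(C)C)(C(C)C)OS(=O)(=O)C(F)(F)F
Why: Julia-type oxidation of the lithium acetylide by the electrophilic oxygen of t-BuOOLi gives the ynolate, which the bulky silyl triflate should trap on oxygen and not on carbon.

Step 12
Reactants: 16 (2E,5R)-6-(3,4-dimethoxyphenyl)-4-methoxy-5-methyl-2-(prop-2-en-1-yl)hex-2-enoyl chloride; 19 triisopropylsiloxyacetylene
Product: 23 (6R)-6-[(2R)-1-(3,4-dimethoxyphenyl)propan-2-yl]-6-methoxy-4-(prop-2-en-1-yl)-3-[tri(propan-2-yl)silyloxy]cyclohexa-2,4-dien-1-one, via vinylketene 20 (not isolated), via cyclobutenone 21 (not isolated), via dienylketene 22 (not isolated)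
Conditions: 19 (excess), Et3N, toluene, slow addition of 16 at 40 °C; then 90 °C; chromatographic separation from the C4 epimer
Reagents that add atoms: none
Why: Et3N removes the γ-hydrogen on C4 of 16 in a 1,4-dehydrochlorination to give vinylketene 20, whose ketene carbon (future C5) is attacked by the nucleophilic CH terminus of 19 (C5–C6) with closure of C1–C2 to cyclobutenone 21, and release of four-ring strain then drives conrotatory 4π opening to dienylketene 22. Thermal disrotatory 6π electrocyclisation of 22 forms C4–C5 and closes the six-membered ring A, and because C4 then carries OMe and C7 and no hydrogen, no enolisation to a phenol is possible and the sequence should stop at dienone 23. The closest known reaction type is the Danheiser benzannulation of vinylketenes with siloxyalkynes, joined to the known generation of vinylketenes from enoyl chlorides with Et3N and the known thermal closure of dienylketenes to 6,6-disubstituted cyclohexa-2,4-dienones. The new stereocentre C4 is set in the 6π closure under the control of the adjacent C7 stereocentre alone (allylic strain holds the C7–H bond near the plane of the enol ether, so the ketene carbon passes either methyl or the arylmethyl group), a weak bias, so the (4R) isomer 23 is expected to need separation from its C4 epimer. The step needs [2+2] regioselectivity, which the polarisation of the ynol ether secures, and 6π closure in preference to [2+2] of the ketene onto the allyl alkene, which the reversible 4π opening and the fast closure onto the electron-rich enol-ether terminus should favour. The C2=C3 geometry and the C4 configuration of 16 are both lost in 20, so neither has to be controlled beforehand.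

Step 13
Reactants: 23 (6R)-6-[(2R)-1-(3,4-dimethoxyphenyl)propan-2-yl]-6-methoxy-4-(prop-2-en-1-yl)-3-[tri(propan-2-yl)silyloxy]cyclohexa-2,4-dien-1-one
Product: 25 (4R)-4-[(2R)-1-(3,4-dimethoxyphenyl)propan-2-yl]-4,5-dimethoxy-2-(prop-2-en-1-yl)cyclohexa-2,5-dien-1-one (the target), via O-methylated cation tetrafluoroborate 24 (not isolated)
Conditions: Me3OBF4, 2,6-di-tert-butyl-4-methylpyridine, CH2Cl2, 0 °C; then CsF, MeCN, 0 °C
Reagents that add atoms: trimethyloxonium tetrafluoroborate, C[O+](C)C.F[B-](F)(F)F
Why: Proposed new method: the carbonyl oxygen on C5 is the donor terminus of the O1–C1=C6–C5=O vinylogous silyl ester and should be the most nucleophilic site toward a hard methyl donor, giving the 1-siloxy-5-methoxy cyclohexadienyl cation 24, from which fluoride removes silicon at O1 so that the ketone is released at C1 and the methyl enol ether stays at C5 with C4 and C7 untouched; the closest known reaction types are O-alkylation of 3-alkoxy-enones by trialkyloxonium salts to 1,3-dialkoxyallyl cations and fluoride desilylation of silyloxycarbenium ions.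

**Compound list**

1 | (S)-4-benzyl-3-propanoyl-1,3-oxazolidin-2-one | CCC(=O)N1[C@@H](Cc2ccccc2)COC1=O | starting material
2 | 3,4-dimethoxybenzyl bromide | COc1ccc(CBr)cc1OC | starting material
3 | (S)-4-benzyl-3-[(2R)-3-(3,4-dimethoxyphenyl)-2-methylpropanoyl]-1,3-oxazolidin-2-one | COc1ccc(C[C@@H](C)C(=O)N2[C@@H](Cc3ccccc3)COC2=O)cc1OC | intermediate
4 | (2R)-3-(3,4-dimethoxyphenyl)-2-methylpropan-1-ol | COc1ccc(C[C@@H](C)CO)cc1OC | intermediate
5 | (2R)-3-(3,4-dimethoxyphenyl)-2-methylpropanal | COc1ccc(C[C@@H](C)C=O)cc1OC | intermediate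
6 | vinylmagnesium bromide | C=C[Mg]Br | starting material
7 | (4R)-5-(3,4-dimethoxyphenyl)-4-methylpent-1-en-3-ol, C3 epimers | C=CC(O)[C@H](C)Cc1ccc(OC)c(OC)c1 | intermediate
8 | 4-[(2R)-3-methoxy-2-methylpent-4-en-1-yl]-1,2-dimethoxybenzene, C3 epimers | C=CC(OC)[C@H](C)Cc1ccc(OC)c(OC)c1 | intermediate
9 | 3-[(2R)-3-(3,4-dimethoxyphenyl)-1-methoxy-2-methylpropyl]-1,2,4-trioxolane (ozonide) | C1OOC(O1)C(OC)[C@H](C)Cc2ccc(OC)c(OC)c2 | intermediate
10 | (3R)-4-(3,4-dimethoxyphenyl)-2-methoxy-3-methylbutanal, C2 epimers | O=CC(OC)[C@H](C)Cc1ccc(OC)c(OC)c1 | intermediate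
11 | triethyl phosphonoacetate | CCOC(=O)CP(=O)(OCC)OCC | starting material
12 | allyl bromide | C=CCBr | starting material
13 | ethyl 2-(diethoxyphosphoryl)pent-4-enoate | C=CCC(C(=O)OCC)P(=O)(OCC)OCC | intermediate
14 | ethyl (2E,5R)-6-(3,4-dimethoxyphenyl)-4-methoxy-5-methyl-2-(prop-2-en-1-yl)hex-2-enoate, C4 epimers | CCOC(=O)/C(CC=C)=C/C(OC)[C@H](C)Cc1ccc(OC)c(OC)c1 | intermediate
15 | (2E,5R)-6-(3,4-dimethoxyphenyl)-4-methoxy-5-methyl-2-(prop-2-en-1-yl)hex-2-enoic acid, C4 epimers | OC(=O)/C(CC=C)=C/C(OC)[C@H](C)Cc1ccc(OC)c(OC)c1 | intermediate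
16 | (2E,5R)-6-(3,4-dimethoxyphenyl)-4-methoxy-5-methyl-2-(prop-2-en-1-yl)hex-2-enoyl chloride, C4 epimers | ClC(=O)/C(CC=C)=C/C(OC)[C@H](C)Cc1ccc(OC)c(OC)c1 | intermediate
17 | acetylene | C#C | starting material
18 | lithium ethynolate | [Li+].[O-]C#C | intermediate
19 | triisopropylsiloxyacetylene | C#CO[Si](C(C)C)(C(C)C)C(C)C | intermediate
20 | (5R)-6-(3,4-dimethoxyphenyl)-4-methoxy-5-methyl-2-(prop-2-en-1-yl)hexa-1,3-dien-1-one (vinylketene, enol ether geometry undefined) | C=CCC(=C=O)C=C(OC)[C@H](C)Cc1ccc(OC)c(OC)c1 | intermediate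
21 | 4-[(3R)-4-(3,4-dimethoxyphenyl)-2-methoxy-3-methylbut-1-en-1-yl]-4-(prop-2-en-1-yl)-3-[tri(propan-2-yl)silyloxy]cyclobut-2-en-1-one | C=CCC1(C=C(OC)[C@H](C)Cc2ccc(OC)c(OC)c2)C(=O)C=C1O[Si](C(C)C)(C(C)C)C(C)C | intermediate
22 | (7R)-8-(3,4-dimethoxyphenyl)-6-methoxy-7-methyl-4-(prop-2-en-1-yl)-3-[tri(propan-2-yl)silyloxy]octa-1,3,5-trien-1-one (dienylketene) | C=CCC(C=C(OC)[C@H](C)Cc1ccc(OC)c(OC)c1)=C(C=C=O)O[Si](C(C)C)(C(C)C)C(C)C | intermediate
23 | (6R)-6-[(2R)-1-(3,4-dimethoxyphenyl)propan-2-yl]-6-methoxy-4-(prop-2-en-1-yl)-3-[tri(propan-2-yl)silyloxy]cyclohexa-2,4-dien-1-one | C=CCC1=C[C@](OC)([C@H](C)Cc2ccc(OC)c(OC)c2)C(=O)C=C1O[Si](C(C)C)(C(C)C)C(C)C | intermediate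
24 | O-methylated cation of 23 as its tetrafluoroborate (5-methoxy-1-silyloxy cyclohexadienyl cation, drawn as the silyloxonium form) | C=CCC1=C[C@](OC)([C@H](C)Cc2ccc(OC)c(OC)c2)C(OC)=CC1=[O+][Si](C(C)C)(C(C)C)C(C)C.F[B-](F)(F)F | intermediate
25 | (4R)-4-[(2R)-1-(3,4-dimethoxyphenyl)propan-2-yl]-4,5-dimethoxy-2-(prop-2-en-1-yl)cyclohexa-2,5-dien-1-one | C=CCC1=C[C@](OC)([C@H](C)Cc2ccc(OC)c(OC)c2)C(OC)=CC1=O | target

**Step count and risks**

Total step count: 13. Longest linear sequence: 11 steps (steps 1 to 6, 8 to 10, 12 and 13).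

Steps most likely to fail:

1. Step 13. The methyl group may be delivered to C6 or to an ether oxygen instead of the C5 carbonyl oxygen. Cation 24 is also a cyclohexadienyl cation with the quaternary C4 next to its termini, so a C4 substituent may undergo a 1,2-shift followed by aromatisation before fluoride removes the silyl group. The fallback uses known chemistry only, sets out from 23 and comes back at 25. Bu4NF buffered with AcOH in THF at 0 °C should cleave the silyl enol ether to the enolised 1,3-dione (6R)-6-[(2R)-1-(3,4-dimethoxyphenyl)propan-2-yl]-3-hydroxy-6-methoxy-4-(prop-2-en-1-yl)cyclohexa-2,4-dien-1-one F1. O-Methylation of F1 with Me3SiCHN2 in toluene/MeOH is expected to give 25 together with the regioisomeric vinylogous ester (6R)-6-[(2R)-1-(3,4-dimethoxyphenyl)propan-2-yl]-3,6-dimethoxy-4-(prop-2-en-1-yl)cyclohexa-2,4-dien-1-one F2, to be separated by chromatography. F2 can be returned to F1 with dilute aqueous HCl in THF and methylated again.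

2. Step 12. Poor facial selectivity in the 6π ring closure: C7 distinguishes the two faces of the C4 terminus only through methyl against arylmethyl, so a large share of the material may form as the C4 epimer, and the two epimers will need a secure assignment. The fallback sets out from 16 through the step as written and comes back at 23. The separated C4 epimer (6S)-6-[(2R)-1-(3,4-dimethoxyphenyl)propan-2-yl]-6-methoxy-4-(prop-2-en-1-yl)-3-[tri(propan-2-yl)silyloxy]cyclohexa-2,4-dien-1-one F3 is irradiated at 365 nm in degassed toluene at room temperature with no nucleophile present. The photochemical ring opening known for 6,6-disubstituted cyclohexa-2,4-dienones should regenerate dienylketene 22, which recloses in the dark to 23 and F3, and the cycle is repeated on recovered F3.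

3. Step 11. Disproportionation of monolithium acetylide on warming, and silylation on carbon or hydrolysis of the unsubstituted ynolate, may leave too little 19. The fallback sets out from 16 and comes back at 25. Commercial ethoxyacetylene replaces 19 under the conditions of step 12 and should give, by the same cascade, the ethyl vinylogous ester (6R)-3-ethoxy-6-[(2R)-1-(3,4-dimethoxyphenyl)propan-2-yl]-6-methoxy-4-(prop-2-en-1-yl)cyclohexa-2,4-dien-1-one F4. Dilute aqueous HCl in THF hydrolyses F4 to the 3-hydroxy dienone F1, which is methylated and separated from F2 as in the first fallback.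

**Further compounds**

F1 | step 13 | (6R)-6-[(2R)-1-(3,4-dimethoxyphenyl)propan-2-yl]-3-hydroxy-6-methoxy-4-(prop-2-en-1-yl)cyclohexa-2,4-dien-1-one | C=CCC1=C[C@](OC)([C@H](C)Cc2ccc(OC)c(OC)c2)C(=O)C=C1O
F2 | step 13 | (6R)-6-[(2R)-1-(3,4-dimethoxyphenyl)propan-2-yl]-3,6-dimethoxy-4-(prop-2-en-1-yl)cyclohexa-2,4-dien-1-one | C=CCC1=C[C@](OC)([C@H](C)Cc2ccc(OC)c(OC)c2)C(=O)C=C1OC
F3 | step 12 | (6S)-6-[(2R)-1-(3,4-dimethoxyphenyl)propan-2-yl]-6-methoxy-4-(prop-2-en-1-yl)-3-[tri(propan-2-yl)silyloxy]cyclohexa-2,4-dien-1-one | C=CCC1=C[C@@](OC)([C@H](C)Cc2ccc(OC)c(OC)c2)C(=O)C=C1O[Si](C(C)C)(C(C)C)C(C)C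
F4 | step 11 | (6R)-3-ethoxy-6-[(2R)-1-(3,4-dimethoxyphenyl)propan-2-yl]-6-methoxy-4-(prop-2-en-1-yl)cyclohexa-2,4-dien-1-one | C=CCC1=C[C@](OC)([C@H](C)Cc2ccc(OC)c(OC)c2)C(=O)C=C1OCC
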